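**Plan**

- Retrosynthetically, the formyl group is masked as a dimethyl acetal and the pyrrole is cut at C3–C4 and N1–C5. The next cuts are the oxime C=N bond and the bond between the ketone carbon and the C22 chain.
- Enabling feature: ring atoms C4 and C5 carry only hydrogen and so are one acetylene unit. C2 (formyl-bearing) and C3 (henicosyl-bearing) are the oxime carbon and the only enolisable methylene of 1,1-dimethoxytetracosan-2-one oxime.
- Forward, the docosyl chain is joined to a two-carbon acetal unit (Grignard reagent plus Weinreb amide) and the ketone is oximated. The single ring, the pyrrole, is then closed with acetylene, and the acetal is hydrolysed last.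
- Stereochemistry: the target has no stereocentre and no stereogenic double bond, so nothing has to be set.

Key step: step 4

Remark: because the target is achiral, the structure drawn is its only stereoisomer. The oxime is carried forward as its E/Z mixture, since both isomers converge on the same enamine tautomer.

**Route**

Step 1
Reactants: 1 methyl dimethoxyacetate
Product: 2 N,2,2-trimethoxy-N-methylacetamide
Conditions: MeNH(OMe)·HCl, i-PrMgCl, THF, −20 to 0 °C; aq. NH4Cl
Reagents that add atoms: N,O-dimethylhydroxylamine hydrochloride, CNOC.Cl
Why: The chloromagnesium amide formed in the flask displaces methoxide from the activated α,α-dialkoxy ester (ester aminolysis to a Weinreb amide), and the acetal is inert to the basic medium.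

Step 2
Reactants: 3 1-bromodocosane; 2 N,2,2-trimethoxy-N-methylacetamide
Product: 5 1,1-dimethoxytetracosan-2-one, via docosylmagnesium bromide 4 (not isolated)
Conditions: Mg, I2 (cat.), THF, 50 °C; then 2, THF, 0 °C to rt; sat. aq. NH4Cl
Reagents that add atoms: none
Why: In this Weinreb ketone synthesis the Grignard adduct is held as a magnesium chelate until the mildly acidic quench, so no second addition should occur, and the buffered work-up leaves the acetal intact.

Step 3
Reactants: 5 1,1-dimethoxytetracosan-2-one
Product: 6 1,1-dimethoxytetracosan-2-one oxime (E/Z mixture)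
Conditions: NH2OH·HCl, NaOAc, EtOH/THF, 60 °C
Reagents that add atoms: hydroxylamine hydrochloride, NO.Cl
Why: Acetate-buffered oxime condensation of a ketone is routine, and an acetal next to a C=O or C=N carbon resists hydrolysis at this pH because its oxocarbenium ion is destabilised.

Step 4
Reactants: 6 1,1-dimethoxytetracosan-2-one oxime; 7 acetylene
Product: 10 2-(dimethoxymethyl)-3-henicosyl-1H-pyrrole, via O-vinyl oxime 8 (not isolated), via imino aldehyde 9 (not isolated)
Conditions: KOH (1 equiv), DMSO, HC≡CH (1 atm, slow stream), 90 °C; then H2O, Et2O; filtration through basic Al2O3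
Reagents that add atoms: none
Why: KOH in DMSO converts 6 into its oximate, which adds to acetylene to give O-vinyl oxime 8; a 1,3-prototropic shift toward the C3 methylene gives the N-(vinyloxy)enamine, whose hetero-Cope [3,3] shift breaks the N–O bond and forms the future C3–C4 bond, delivering imino aldehyde 9. The imine nitrogen then adds to the aldehyde carbon in a 5-exo-trig closure that forms N1–C5, and loss of water followed by a 3H- to 1H-pyrrole hydrogen shift gives the aromatic ring. This is the Trofimov pyrrole synthesis, a known reaction of ketoximes having an α-methylene group with acetylene in superbasic media; no stereocentre is formed. Two selectivities are needed: the enamine must form on the chain side, which the substrate secures because the acetal carbon has a single, hindered and less acidic hydrogen and cannot lead to an aromatic pyrrole, so the henicosyl group ends up on C3; and the pyrrole must not be N-vinylated, which atmospheric acetylene pressure, about 90 °C, stopping at consumption of 6 and the flanking dimethoxymethyl group should hold back. The dimethyl acetal is inert to hydroxide and carries the formyl carbon through at the aldehyde oxidation level.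

Step 5
Reactants: 10 2-(dimethoxymethyl)-3-henicosyl-1H-pyrrole
Product: 11 3-henicosyl-1H-pyrrole-2-carbaldehyde
Conditions: AcOH/THF/H2O, 0 °C to rt, dilute
Reagents that add atoms: water, O
Why: In this acid-catalysed acetal hydrolysis the pyrrole nitrogen lone pair assists ionisation, so weak acid should suffice, and the product is a vinylogous formamide that is no longer prone to further reaction.

**Compound list**

1 | methyl dimethoxyacetate | COC(OC)C(=O)OC | starting material
2 | N,2,2-trimethoxy-N-methylacetamide | COC(OC)C(=O)N(C)OC | intermediate
3 | 1-bromodocosane | CCCCCCCCCCCCCCCCCCCCCCBr | starting material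
4 | docosylmagnesium bromide | CCCCCCCCCCCCCCCCCCCCCC[Mg]Br | intermediate
5 | 1,1-dimethoxytetracosan-2-one | CCCCCCCCCCCCCCCCCCCCCCC(=O)C(OC)OC | intermediate
6 | 1,1-dimethoxytetracosan-2-one oxime (E/Z mixture) | CCCCCCCCCCCCCCCCCCCCCCC(=NO)C(OC)OC | intermediate
7 | acetylene | C#C | starting material
8 | 1,1-dimethoxytetracosan-2-one O-vinyl oxime | CCCCCCCCCCCCCCCCCCCCCCC(=NOC=C)C(OC)OC | intermediate
9 | 3-(1-imino-2,2-dimethoxyethyl)tetracosanal | CCCCCCCCCCCCCCCCCCCCCC(CC=O)C(=N)C(OC)OC | intermediate
10 | 2-(dimethoxymethyl)-3-henicosyl-1H-pyrrole | CCCCCCCCCCCCCCCCCCCCCc1cc[nH]c1C(OC)OC | intermediate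
11 | 3-henicosyl-1H-pyrrole-2-carbaldehyde | CCCCCCCCCCCCCCCCCCCCCc1cc[nH]c1C=O | target

**Summary**

Total step count: 5. Longest linear sequence: 5 steps (1 → 2 → 5 → 6 → 10 → 11).

**Steps most likely to fail**

1. Step 4. Three processes could divert material. The pyrrole nitrogen may react on with acetylene (N-vinylation). The enamine may form toward the acetal carbon and end in a non-aromatic 3H-pyrrole. The pyrrolide may expel methoxide from the acetal and oligomerise, and slow dissolution of the waxy oxime in DMSO would lengthen the exposure. The fallback forms the same two ring bonds by enolate alkylation and Paal–Knorr condensation. It sets out from ketone 5, which is deprotonated at the chain methylene with LDA in THF/DMPU at −78 °C and alkylated with allyl bromide to give 1,1-dimethoxy-3-(prop-2-en-1-yl)tetracosan-2-one F1. Ozonolysis (O3, CH2Cl2/MeOH, −78 °C, then Me2S) should give 3-(2,2-dimethoxyacetyl)tetracosanal F2, the oxo analogue of 9. Condensation with ammonium acetate in methanol then closes the pyrrole and returns to 10.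

2. Step 2. Magnesium insertion into the waxy C22 bromide may be sluggish and accompanied by Wurtz-type homocoupling, and the long-chain organomagnesium may precipitate on cooling before it meets the amide. The fallback avoids an organomagnesium altogether. It sets out from 3, which is converted with sodium benzenesulfinate in DMF at 80 °C into (docosylsulfonyl)benzene F3. The α-sulfonyl carbanion of F3 (n-BuLi, THF, −78 °C, two equivalents of anion) is acylated with ester 1 to give 1,1-dimethoxy-3-(phenylsulfonyl)tetracosan-2-one F4. Reductive desulfonylation with aluminium amalgam in aqueous THF returns to 5.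

3. Step 5. Ionisation of the acetal gives an azafulvenium ion that may be trapped by the free C5 position of a second pyrrole faster than by water, leading to self-condensation. The fallback deactivates the ring before unmasking. It sets out from 10, which is acylated on nitrogen with Boc2O and catalytic DMAP in MeCN to give tert-butyl 2-(dimethoxymethyl)-3-henicosyl-1H-pyrrole-1-carboxylate F5. Hydrolysis of the acetal on the now electron-poor ring (dilute HCl, THF/H2O) should give tert-butyl 2-formyl-3-henicosyl-1H-pyrrole-1-carboxylate F6. Methanolysis of the carbamate with K2CO3 in MeOH at room temperature returns to 11.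

**Further compounds**

F1 | step 4 | 1,1-dimethoxy-3-(prop-2-en-1-yl)tetracosan-2-one | CCCCCCCCCCCCCCCCCCCCCC(CC=C)C(=O)C(OC)OC
F2 | step 4 | 3-(2,2-dimethoxyacetyl)tetracosanal | CCCCCCCCCCCCCCCCCCCCCC(CC=O)C(=O)C(OC)OC
F3 | step 2 | (docosylsulfonyl)benzene | CCCCCCCCCCCCCCCCCCCCCCS(=O)(=O)c1ccccc1
F4 | step 2 | 1,1-dimethoxy-3-(phenylsulfonyl)tetracosan-2-one | CCCCCCCCCCCCCCCCCCCCCC(S(=O)(=O)c1ccccc1)C(=O)C(OC)OC
F5 | step 5 | tert-butyl 2-(dimethoxymethyl)-3-henicosyl-1H-pyrrole-1-carboxylate | CCCCCCCCCCCCCCCCCCCCCc1ccn(C(=O)OC(C)(C)C)c1C(OC)OC
F6 | step 5 | tert-butyl 2-formyl-3-henicosyl-1H-pyrrole-1-carboxylate | CCCCCCCCCCCCCCCCCCCCCc1ccn(C(=O)OC(C)(C)C)c1C=O
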